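**Retrosynthetic overview**
1. Target ⇒ linoleic acid + 3,5-bis[(2R)-3-hydroxy-2-mesyloxy-3-methylbutyl]indole. One base cascade: the C3 chain undergoes a stereoinvertive 1,2-indolyl shift (spirocyclopropane-indolenine, opened by the carboxylate at CH2) and the C5 chain closes to the oxirane.
2. Bis-mesylate ⇒ pseudo-symmetric bis-diol ⇒ bis(α-hydroxy methyl ester), by exhaustive MeMgBr addition and selective mesylation.
3. Key C5–CH2 bond ⇒ blue-light nickel/iridium photoredox cross-electrophile coupling of the aryl bromide with the bromohydrin of methyl (R)-glycidate. C3–CH2 bond ⇒ Friedel–Crafts opening of the same glycidate by 5-bromoindole.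
4. Rings: the indole is bought; the transient spirocyclopropane forms first and the oxirane second, both in the last step. Both stereocentres come from methyl (R)-glycidate.

Assumption: methyl (2R)-oxirane-2-carboxylate (L-serine-derived) is taken as a cheap commercial chiral-pool material, and linoleic acid is bought as the pure (9Z,12Z) isomer.

**Step 1**
Reactants: 1 5-bromo-1H-indole; 2 methyl (2R)-oxirane-2-carboxylate
Product: 3 methyl (2R)-3-(5-bromo-1H-indol-3-yl)-2-hydroxypropanoate
Conditions: SnCl4 (1.2 equiv), CH2Cl2, −78 → 0 °C; aqueous work-up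
Reagents that add atoms: none
Why: Lewis-acid-mediated Friedel–Crafts alkylation (epoxide opening), in which SnCl4 chelates the oxirane oxygen and ester carbonyl of 2 and indole C3 attacks the unsubstituted CH2 terminus, so the bought (R)-carbinol centre is not touched.

**Step 2**
Reactants: 3 methyl (2R)-3-(5-bromo-1H-indol-3-yl)-2-hydroxypropanoate; 2 methyl (2R)-oxirane-2-carboxylate
Product: 5 dimethyl (2R,2'R)-3,3'-(1H-indole-3,5-diyl)bis(2-hydroxypropanoate), via bromohydrin 4 (not isolated)
Conditions: 2 (1.6 equiv), LiBr, AcOH, DME, rt, 2 h; then 3, Ir[dF(CF3)ppy]2(dtbbpy)PF6 (1 mol%), NiCl2·dme (5 mol%), dtbbpy (5 mol%), (Me3Si)3SiH (1.2 equiv), Na2CO3 (2 equiv), DME, blue LEDs (450 nm), rt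
Reagents that add atoms: none
Why: Silyl-radical-mediated nickel/photoredox cross-electrophile coupling, in which LiBr/AcOH first opens 2 at CH2 to bromohydrin 4 (the descriptor becomes S by CIP priority only), the photogenerated silyl radical abstracts its bromine, and the primary radical is captured by the aryl–nickel species from 3 to forge the C5–CH2 bond one carbon away from the retained stereocentre.

**Step 3**
Reactants: 5 dimethyl (2R,2'R)-3,3'-(1H-indole-3,5-diyl)bis(2-hydroxypropanoate)
Product: 6 (2R,2'R)-1,1'-(1H-indole-3,5-diyl)bis(3-methylbutane-2,3-diol)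
Conditions: MeMgBr (10 equiv), THF, 0 °C → rt; aq. NH4Cl
Reagents that add atoms: methylmagnesium bromide, C[Mg]Br
Why: Double Grignard addition to each α-hydroxy ester gives the two tertiary carbinols, the α-alkoxides formed first suppressing enolisation so both (R)-centres survive.

**Step 4**
Reactants: 6 (2R,2'R)-1,1'-(1H-indole-3,5-diyl)bis(3-methylbutane-2,3-diol)
Product: 7 3,5-bis[(2R)-3-hydroxy-3-methyl-2-(methylsulfonyloxy)butyl]-1H-indole
Conditions: MsCl (2.3 equiv), pyridine, CH2Cl2, 0 °C; used crude and cold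
Reagents that add atoms: methanesulfonyl chloride, CS(=O)(=O)Cl
Why: Selective O-sulfonylation, since under MsCl/pyridine (no sulfene) only the two secondary hydroxyls react while the tertiary carbinols and the indole N–H are inert, and no bond to a stereocentre is broken.

**Step 5**
Reactants: 7 3,5-bis[(2R)-3-hydroxy-3-methyl-2-(methylsulfonyloxy)butyl]-1H-indole; 8 (9Z,12Z)-octadeca-9,12-dienoic acid (linoleic acid)
Product: 11 (2S)-2-[5-[[(2S)-3,3-dimethyloxiran-2-yl]methyl]-1H-indol-3-yl]-3-hydroxy-3-methylbutyl (9Z,12Z)-octadeca-9,12-dienoate (CNP0149105.1), via spirocyclopropane mesylate 9 (not isolated), via spirocyclopropane epoxide 10 (not isolated)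
Conditions: KN(SiMe3)2 (1.0 equiv), THF (0.02 M), −40 °C → rt; KN(SiMe3)2 (1.0 equiv), −40 → 0 °C; then 8 (3 equiv), 0 °C → rt
Reagents that add atoms: none
Why: Proposed new method: a base-triggered stereoinvertive 1,2-shift of the indol-3-yl group with carboxylate capture, in which the first equivalent of base removes only N–H and the indolide C3 displaces the adjacent secondary mesylate by 3-exo-tet SN2 attack (inversion, creating the C3–C bond of the future (S)-centre) to give spirocyclopropane-indolenine 9, the second equivalent forms the C5-chain tertiary alkoxide that closes the (S)-oxirane with inversion (10), and linoleic acid then protonates the indolenine nitrogen so that its carboxylate opens the activated cyclopropane at the unhindered CH2, re-aromatising the indole without touching the new stereocentre; the closest known reaction types are the formation of spiro[cyclopropane-1,3'-indolenines] from tryptophyl sulfonates with their solvolytic ring-opening (phenonium-type 1,2-aryl shift) and the hydroxy-mesylate to epoxide closure.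

**Compound list**
1 | 5-bromo-1H-indole | Brc1ccc2[nH]ccc2c1 | starting material
2 | methyl (2R)-oxirane-2-carboxylate | COC(=O)[C@H]1CO1 | starting material
3 | methyl (2R)-3-(5-bromo-1H-indol-3-yl)-2-hydroxypropanoate | COC(=O)[C@H](O)Cc1c[nH]c2ccc(Br)cc12 | intermediate
4 | methyl (2S)-3-bromo-2-hydroxypropanoate | COC(=O)[C@H](O)CBr | intermediate
5 | dimethyl (2R,2'R)-3,3'-(1H-indole-3,5-diyl)bis(2-hydroxypropanoate) | COC(=O)[C@H](O)Cc1c[nH]c2ccc(C[C@@H](O)C(=O)OC)cc12 | intermediate
6 | (2R,2'R)-1,1'-(1H-indole-3,5-diyl)bis(3-methylbutane-2,3-diol) | CC(C)(O)[C@H](O)Cc1c[nH]c2ccc(C[C@@H](O)C(C)(C)O)cc12 | intermediate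
7 | 3,5-bis[(2R)-3-hydroxy-3-methyl-2-(methylsulfonyloxy)butyl]-1H-indole | CC(C)(O)[C@H](OS(C)(=O)=O)Cc1c[nH]c2ccc(C[C@@H](OS(C)(=O)=O)C(C)(C)O)cc12 | intermediate
8 | (9Z,12Z)-octadeca-9,12-dienoic acid | CCCCC/C=C\C/C=C\CCCCCCCC(=O)O | starting material
9 | (2R)-3-hydroxy-1-[(2R)-2-(2-hydroxypropan-2-yl)spiro[cyclopropane-1,3'-indol]-5'-yl]-3-methylbutan-2-yl methanesulfonate (both epimers at the spiro carbon) | CC(C)(O)[C@@H]1CC12C=Nc3ccc(C[C@@H](OS(C)(=O)=O)C(C)(C)O)cc23 | intermediate
10 | 2-[(2R)-5'-[[(2S)-3,3-dimethyloxiran-2-yl]methyl]spiro[cyclopropane-1,3'-indol]-2-yl]propan-2-ol (both epimers at the spiro carbon) | CC(C)(O)[C@@H]1CC12C=Nc3ccc(C[C@@H]4OC4(C)C)cc23 | intermediate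
11 | (2S)-2-[5-[[(2S)-3,3-dimethyloxiran-2-yl]methyl]-1H-indol-3-yl]-3-hydroxy-3-methylbutyl (9Z,12Z)-octadeca-9,12-dienoate | CCCCC/C=C\C/C=C\CCCCCCCC(=O)OC[C@H](c1c[nH]c2ccc(C[C@@H]3OC3(C)C)cc12)C(C)(C)O | target

**Totals**
Total step count: 5. Longest linear sequence: 5 steps (1 → 3 → 5 → 6 → 7 → 11).

**Three steps most likely to fail**

Step 5 (the proposed new cascade) carries the highest risk. The C3-chain tertiary alkoxide may close its own oxirane before the indolide carbon attacks, the spirocyclopropane may revert under excess base, or the carboxylate may open the cyclopropane at the wrong carbon. The fallback uses known chemistry, sets out from 1 and comes back at 11; it builds the C3 chain by a classical intermolecular indolyl-Grignard epoxide opening instead of the shift.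
- Methyl (2S)-oxirane-2-carboxylate (the commercial enantiomer of 2) with MeMgCl (THF, −78 °C) gives (2S)-2-(oxiran-2-yl)propan-2-ol F1.
- Payne rearrangement (NaH, THF, 0 °C → rt) converts it, with inversion at the carbinol carbon, into [(2R)-3,3-dimethyloxiran-2-yl]methanol F2.
- 1 is N-metalated with i-PrMgCl to 5-bromoindol-1-ylmagnesium chloride F3. Its C3 opens the chloromagnesium alkoxide of F2 at the secondary oxirane carbon (SN2, inversion) to give (2S)-2-(5-bromo-1H-indol-3-yl)-3-methylbutane-1,3-diol F4.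
- Under the conditions of step 2 (coupling with 4), F4 gives methyl (2R)-3-[3-[(2S)-1,3-dihydroxy-3-methylbutan-2-yl]-1H-indol-5-yl]-2-hydroxypropanoate F5.
- Under the conditions of step 3 (MeMgBr), F5 gives (2S)-2-[5-[(2R)-2,3-dihydroxy-3-methylbutyl]-1H-indol-3-yl]-3-methylbutane-1,3-diol F6.
- The only primary hydroxyl is acylated with linoleoyl chloride (2,4,6-collidine, CH2Cl2, −40 °C) to give (2S)-2-[5-[(2R)-2,3-dihydroxy-3-methylbutyl]-1H-indol-3-yl]-3-hydroxy-3-methylbutyl (9Z,12Z)-octadeca-9,12-dienoate F7.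
- Mesylation of the remaining secondary hydroxyl (MsCl, pyridine, 0 °C) gives (2S)-3-hydroxy-2-[5-[(2R)-3-hydroxy-3-methyl-2-(methylsulfonyloxy)butyl]-1H-indol-3-yl]-3-methylbutyl (9Z,12Z)-octadeca-9,12-dienoate F8.
- DBU (CH2Cl2, rt) closes the (S)-oxirane with inversion to deliver 11.

Step 2 (photoredox coupling) may suffer from re-closure of the free bromohydrin to the glycidate or from protodebromination of the electron-rich aryl bromide. The fallback sets out from 3 and comes back at 6; it replaces the halide radical precursor by a decarboxylative one from a different chiral-pool acid.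
- Commercial (R)-2-(2,2-dimethyl-5-oxo-1,3-dioxolan-4-yl)acetic acid (D-malic acid acetonide) is esterified with N-hydroxyphthalimide (DIC, DMAP, CH2Cl2) to give 1,3-dioxoisoindolin-2-yl 2-[(4R)-2,2-dimethyl-5-oxo-1,3-dioxolan-4-yl]acetate F9.
- Thermal nickel-catalysed reductive decarboxylative arylation of 3 with F9 (NiBr2·dme, dtbbpy, Zn, DMA, rt) gives methyl (2R)-3-[5-[[(4R)-2,2-dimethyl-5-oxo-1,3-dioxolan-4-yl]methyl]-1H-indol-3-yl]-2-hydroxypropanoate F10.
- Excess MeMgBr under the conditions of step 3 opens both the dioxolanone and the methyl ester to give 6 directly.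

Step 1 (Friedel–Crafts opening) may give indole oligomers or chlorohydrin from chloride attack on the glycidate. The fallback sets out from 1 and comes back at 3; it activates the nucleophile instead of the electrophile.
- 1 with EtMgBr (Et2O, 0 °C) gives 5-bromoindol-1-ylmagnesium bromide F11.
- The C3 carbon of F11 opens 2 at the CH2 terminus (classical indolyl-Grignard epoxide opening, CH2Cl2/Et2O, −20 °C → rt) to give 3.

**Further compounds**
F1 | step 5 | (2S)-2-(oxiran-2-yl)propan-2-ol | CC(C)(O)[C@@H]1CO1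
F2 | step 5 | [(2R)-3,3-dimethyloxiran-2-yl]methanol | CC1(C)O[C@@H]1CO
F3 | step 5 | 5-bromoindol-1-ylmagnesium chloride | Brc1ccc2n([Mg]Cl)ccc2c1
F4 | step 5 | (2S)-2-(5-bromo-1H-indol-3-yl)-3-methylbutane-1,3-diol | OC[C@H](c1c[nH]c2ccc(Br)cc12)C(C)(C)O
F5 | step 5 | methyl (2R)-3-[3-[(2S)-1,3-dihydroxy-3-methylbutan-2-yl]-1H-indol-5-yl]-2-hydroxypropanoate | OC[C@H](c1c[nH]c2ccc(C[C@@H](O)C(=O)OC)cc12)C(C)(C)O
F6 | step 5 | (2S)-2-[5-[(2R)-2,3-dihydroxy-3-methylbutyl]-1H-indol-3-yl]-3-methylbutane-1,3-diol | OC[C@H](c1c[nH]c2ccc(C[C@@H](O)C(C)(C)O)cc12)C(C)(C)O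
F7 | step 5 | (2S)-2-[5-[(2R)-2,3-dihydroxy-3-methylbutyl]-1H-indol-3-yl]-3-hydroxy-3-methylbutyl (9Z,12Z)-octadeca-9,12-dienoate | CCCCC/C=C\C/C=C\CCCCCCCC(=O)OC[C@H](c1c[nH]c2ccc(C[C@@H](O)C(C)(C)O)cc12)C(C)(C)O
F8 | step 5 | (2S)-3-hydroxy-2-[5-[(2R)-3-hydroxy-3-methyl-2-(methylsulfonyloxy)butyl]-1H-indol-3-yl]-3-methylbutyl (9Z,12Z)-octadeca-9,12-dienoate | CCCCC/C=C\C/C=C\CCCCCCCC(=O)OC[C@H](c1c[nH]c2ccc(C[C@@H](OS(C)(=O)=O)C(C)(C)O)cc12)C(C)(C)O
F9 | step 2 | 1,3-dioxoisoindolin-2-yl 2-[(4R)-2,2-dimethyl-5-oxo-1,3-dioxolan-4-yl]acetate | O=C(ON2C(=O)c3ccccc3C2=O)C[C@H]1OC(C)(C)OC1=O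
F10 | step 2 | methyl (2R)-3-[5-[[(4R)-2,2-dimethyl-5-oxo-1,3-dioxolan-4-yl]methyl]-1H-indol-3-yl]-2-hydroxypropanoate | COC(=O)[C@H](O)Cc1c[nH]c2ccc(C[C@H]3OC(C)(C)OC3=O)cc12
F11 | step 1 | 5-bromoindol-1-ylmagnesium bromide | Brc1ccc2n([Mg]Br)ccc2c1
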